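The easy step in this flask is the rise of tautomer from substrate. What matters is how many lifetimes of that rise pass before tautomer stops gaining.

| setting | zeta | theta | flask |
|---|---|---|---|
| substrate | 0.75 M | 3 M | 1.5 M |
| solid reagent | 1.42 M | 1.42 M | 1.42 M |
| remark | run made earlier | run made earlier |  |
| time |  |  | 8.0 min |

- zeta (time / min: tautomer / %, target / %): 0.667: 22.6, 0.4; 1.00: 28.0, 0.9; 2.00: 34.2, 1.0; 3.00: 33.7, 5.3; 5.00: 32.3, 4.0; 8.00: 30.4, 9.3
- theta (time / min: tautomer / %, target / %): 0.667: 23.4, 0.8; 1.00: 29.5, 2.1; 2.00: 35.0, 2.9; 3.00: 36.4, 4.3; 5.00: 34.1, 3.7; 8.00: 33.1, 6.8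

(each reading ± 1 percentage point)

- given per volume of solution although it is solid: solid reagent
- at the start none of the solid reagent is in solution

1. time up to 8.0 min at which tautomer stands highest
2. the amount of tautomer, in percent of the substrate charged, at that time

Take the rise by itself. Averaged over zeta and theta, tautomer stands at 23.0% at 0.667 min and at 35.1% at 3.00 min. Taking the later value as the level approached, the lifetime of the rise (its relaxation time) is

τ = −t / ln(1 − early/level) = 0.625 min

This step by itself gives a curve that climbs and has no peak.

Now add the loss. Over 5.00 min from 3.00 min, tautomer falls 3.3 percentage points in zeta and 3.3 points in theta, a steady drain. Tautomer peaks where the remaining gain, (level/τ)·exp(−t/τ), has shrunk to the drain. That gives the peak count, the number of lifetimes from the start to the peak: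

n = ln(level·Δt / (τ·drop)) = 4.44

t = n·τ = 2.78 min

The opening gain is far faster than the drain, but the logarithm compresses that ratio, so the time follows τ more closely than it follows the drain.

Last comes the charge. The flask's substrate, 1.5 M, is the geometric mean of the zeta and theta charges, and those runs drain alike, so τ and the drain carry over. The reckoned peak lies near 3.00 min, so the mean level of 35.1% serves as my height for the flask.

The forecast gives 2.5 min (1.8 min to 3.4 min), earlier than this reckoning, and 35% (33.8% to 36.3%), adding: “The peak is flat, so the time is poorly defined.”

The flask reaches its highest tautomer, 35.6%, at 2.68 min.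

    substrate ⇌ tautomer (K = 0.661, k = 0.00910 s⁻¹)
    coupling partner + tautomer → target (k = 0.0106 L mol⁻¹ s⁻¹)
    solid reagent ⇌ coupling partner, rate k3*(cs3 - [coupling partner]) while solid is left; crystals form when [coupling partner] > cs3 (solubility = 0.0770 M, k = 0.0442 s⁻¹)
    substrate + coupling partner → isomer of the product (k = 0.0100 L mol⁻¹ s⁻¹)

At 4.01 min the flask still holds 34.7% of tautomer. The reckoned time of 2.78 min stands 0.1000 min after the flask's peak. The neighbouring flask with the same charge, read at 3.0 min, stands 4.80 lifetimes of the value read from the runs in, beyond the peak count, and holds 35.5% of tautomer.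

(All runs are calculated from invented constants; noise was put on by code.)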